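**Slow climb.** Product forms slowly in both earlier runs, so they can be read as a nearly steady rate, the product made per litre per minute, with a correction for the level of electrophile.

in all of them: gas 41 mM (held)
- winter: electrophile 1.1 M; run made earlier
- midnight: electrophile 1.8 M; run made earlier
- flask: electrophile 0.80 M; time 30 min

- winter (time / min: product / %, electrophile / %): 1.50: 1.0, 96.2; 5.00: 7.6, 90.9; 8.00: 10.9, 88.6; 12.0: 18.0, 83.3; 20.0: 29.0, 68.9
- midnight (time / min: product / %, electrophile / %): 1.33: 1.4, 97.5; 2.50: 3.0, 97.2; 5.00: 6.2, 95.3; 10.0: 11.6, 89.2; 20.0: 20.8, 78.7

(standard deviation of a reading: 1 percentage point)

- at the start none of the gas is in solution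

* product present at 30 min, in percent of the electrophile charged
* electrophile present at 30 min, in percent of the electrophile charged

**Two rates.** Up to 20.0 min, the readings of the winter run give product made on average at 0.0160 M min⁻¹ at a mean electrophile of 0.941 M. This mean is the charge less half of the product made. Up to 20.0 min, the readings of the midnight run give an average of 0.0187 M min⁻¹ at 1.61 M. From the winter run to the midnight run the level rises by a factor of 1.71, but the rate rises by a factor of 1.17. The ratio of the logarithms of these factors, 0.297, is the rate slope, the apparent reaction order; it is a reading and carries the scatter of both runs.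

**First estimate.** If the flask stayed at its charge of 0.80 M, the slope would give 0.0152 M min⁻¹, and 30 min at that rate makes 57.0% of the charge.

**Weak link.** The electrophile of the flask falls, however, so its charge is too high a level. Taking off half of that product gives a mean level of 0.572 M, a rate of 0.0138 M min⁻¹ and 51.6% product. The last winter reading balances at 97.9%, so the electrophile of the flask is reckoned as the remainder, 48.4%.

**Forecast.** The forecast gives 46% product and 53% electrophile, on the view that “This looks like gas uptake competing with reaction”. Its product stands 5.6 percentage points below the reckoning above.

**The flask.** The flask gives 49.9% product and 49.8% electrophile.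

    electrophile + nucleophile → acid set free + product (k = 1.40 M⁻¹ min⁻¹)
    nucleophile + acid set free ⇌ protonated nucleophile, settled at all times (K = 2000 M⁻¹)
    electrophile + acid set free ⇌ idle adduct, settled at all times (K = 0.590 M⁻¹)
    gas ⇌ nucleophile, rate k4*(csat - [nucleophile]) (kL = 1.10 min⁻¹)

The nucleophile of the flask stands at 0.0203 M at 30.0 min, about half of the saturation concentration of 41 mM. In the neighbouring flask charged with 1.4 M, the slope gives a mean level of 1.13 M and 36.2% product, and that flask holds 36.2% product at 30.0 min.

All runs come from a simulation on assumed constants.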